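The route rests on leaving out, until the end, the four hydroxyls that flank the two depside oxygens: O3 and O5 of ring A (the acid ring) and O3' and O5' of ring B (the middle ring; ring C is the terminal galloyl). With bromine at C3, C5, C3' and C5', each ring carries a single hydroxyl (O4, O4') during assembly, so both aryl esters form without para/meta choice or acyl migration. The key step then turns tetrabromide 9, a benzyl-protected tri-aryl diester, into tetraphenol 12 in one operation by fourfold palladium-catalysed borylation and acidic oxidation of the boronates. Hydrogenolysis of four benzyl groups finishes the synthesis.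

Key step: step 5

Remark on the chemistry: both aryl esters of 9 are esters of phenols with pKa near 6 and are treated as activated esters throughout. For that reason ring B enters as aldehyde 4 (no carboxyl protecting group to remove), step 4 uses no nucleophilic catalyst, and step 5 uses pivalate and an acidic oxidant.

Step 1
Reactants: 1 3,5-dibromo-4-hydroxybenzoic acid
Product: 2 benzyl 3,5-dibromo-4-hydroxybenzoate
Conditions: BnBr (1.05 equiv), KHCO3 (1.05 equiv), DMF, rt
Reagents that add atoms: benzyl bromide, BrCc1ccccc1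
Why: Carboxylate O-alkylation (SN2) should be chemoselective because one equivalent of hydrogen carbonate deprotonates only the carboxylic acid, while the phenol, flanked by two bromines, stays protonated and is a poor nucleophile.

Step 2
Reactants: 3 3,4,5-tris(benzyloxy)benzoic acid; 4 3,5-dibromo-4-hydroxybenzaldehyde
Product: 6 2,6-dibromo-4-formylphenyl 3,4,5-tris(benzyloxy)benzoate, via tri-O-benzylgalloyl chloride 5 (not isolated)
Conditions: (COCl)2, cat. DMF, CH2Cl2, 0 °C to rt, evaporate; then 4, Et3N, DMAP (10 mol%), CH2Cl2, 0 °C to rt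
Reagents that add atoms: oxalyl chloride, O=C(Cl)C(=O)Cl (chlorine of intermediate 5 only; none of its atoms remain in 6)
Why: Vilsmeier-type conversion of the acid into its chloride followed by DMAP-catalysed acylation of the phenoxide of 4 (Schotten–Baumann-type esterification) should be clean, because 4 has a single hydroxyl and any DMAP-mediated reopening of the product ester is degenerate.

Step 3
Reactants: 6 2,6-dibromo-4-formylphenyl 3,4,5-tris(benzyloxy)benzoate
Product: 7 3,5-dibromo-4-[3,4,5-tris(benzyloxy)benzoyloxy]benzoic acid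
Conditions: NaClO2, NaH2PO4, 2-methyl-2-butene, THF/t-BuOH/H2O, 0 °C to rt
Reagents that add atoms: sodium chlorite (NaClO2), [Na+].[O-]Cl=O
Why: Pinnick oxidation (chlorous acid adds to the aldehyde, the adduct fragments to the acid and HOCl, and the alkene traps the HOCl) runs near pH 4, where the aryl ester, the benzyl ethers and the aryl bromides should be untouched, and so delivers the ring C–B acid without a carboxyl protecting group.

Step 4
Reactants: 7 3,5-dibromo-4-[3,4,5-tris(benzyloxy)benzoyloxy]benzoic acid; 2 benzyl 3,5-dibromo-4-hydroxybenzoate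
Product: 9 benzyl 3,5-dibromo-4-{3,5-dibromo-4-[3,4,5-tris(benzyloxy)benzoyloxy]benzoyl}oxybenzoate, via acid chloride 8 (not isolated)
Conditions: (COCl)2, cat. DMF, CH2Cl2, 0 °C to rt, evaporate; then 2, Et3N, CH2Cl2, 0 °C to rt
Reagents that add atoms: oxalyl chloride, O=C(Cl)C(=O)Cl (chlorine of intermediate 8 only; none of its atoms remain in 9)
Why: Acylation of the triethylammonium phenoxide of 2 by the aroyl chloride should be selective, because the acyl chloride of 8 is far more electrophilic than its hindered galloyl ester, no nucleophilic catalyst is present to shuttle the galloyl group, and ring A offers a single hydroxyl.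

Step 5
Reactants: 9 benzyl 3,5-dibromo-4-{3,5-dibromo-4-[3,4,5-tris(benzyloxy)benzoyloxy]benzoyl}oxybenzoate; 10 bis(pinacolato)diboron
Product: 12 benzyl 3,5-dihydroxy-4-{3,5-dihydroxy-4-[3,4,5-tris(benzyloxy)benzoyloxy]benzoyl}oxybenzoate, via tetrakis(pinacolboronate) 11 (not isolated)
Conditions: B2pin2 (6 equiv), Pd(OAc)2 (10 mol%), XPhos (20 mol%), KO2CtBu (12 equiv), 1,4-dioxane, 60 °C; silica plug; then KHSO5 (as Oxone, 2KHSO5·KHSO4·K2SO4), acetone/H2O, 0 °C
Reagents that add atoms: potassium peroxymonosulfate (KHSO5), [K+].[O-]S(=O)(=O)OO (the four new oxygens of 12); bis(pinacolato)diboron 10, CC1(C)OB(OC1(C)C)B1OC(C)(C)C(C)(C)O1 (boryl groups of intermediate 11 only)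
Why: Each C–Br bond adds oxidatively to zerovalent palladium carrying XPhos, pivalate replaces bromide on divalent palladium, the Pd–O bond cleaves the B–B bond of 10 (transmetalation) and reductive elimination forms the aryl–boron bond, four times over to give 11; peroxymonosulfate then adds to each boron, the aryl group shifts from boron to oxygen with loss of sulfate, and water hydrolyses the aryl borates to the phenols of 12. The closest known reaction types are the Miyaura borylation of aryl bromides and the Oxone oxidation of arylboronic esters to phenols, here run four times on one molecule. No ring is closed and no stereocentre is formed; the sites of the new C–O bonds (C3 and C5 of ring A, C3' and C5' of ring B) are fixed by the bromines. The selectivity needed is chemoselectivity for C–Br over the two activated 2,6-disubstituted aryl esters and the benzylic C–O bonds: the bulky, weakly nucleophilic pivalate (a mixed pivalic anhydride, if it formed, would be reopened at the aroyl carbonyl and regenerate the depside), the moderate temperature allowed by the electron-rich biaryl phosphine, and the shielding of both ester oxygens by their two ortho substituents should provide it. The oxidant is acidic and carries neither free peroxide anion nor amine base, so the esters should not be perhydrolysed, and the four hydroxyls are set free only at low pH and 0 °C, where acyl migration from O4 to O3 is slow.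

Step 6
Reactants: 12 benzyl 3,5-dihydroxy-4-{3,5-dihydroxy-4-[3,4,5-tris(benzyloxy)benzoyloxy]benzoyl}oxybenzoate
Product: 13 3,5-dihydroxy-4-{3,5-dihydroxy-4-[(3,4,5-trihydroxybenzoyl)oxy]benzoyl}oxybenzoic acid
Conditions: H2 (1 atm), 10% Pd/C, THF/EtOAc, rt
Reagents that add atoms: none
Why: Heterogeneous hydrogenolysis should cleave the three benzyl ethers of ring C and the benzyl ester of ring A to toluene under neutral, aprotic conditions that leave both aryl ester bonds intact and give acyl migration little opportunity.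

Compound list
1 | 3,5-dibromo-4-hydroxybenzoic acid | O=C(O)c1cc(Br)c(O)c(Br)c1 | starting material
2 | benzyl 3,5-dibromo-4-hydroxybenzoate | O=C(OCc1ccccc1)c1cc(Br)c(O)c(Br)c1 | intermediate
3 | 3,4,5-tris(benzyloxy)benzoic acid | O=C(O)c1cc(OCc2ccccc2)c(OCc2ccccc2)c(OCc2ccccc2)c1 | starting material
4 | 3,5-dibromo-4-hydroxybenzaldehyde | O=Cc1cc(Br)c(O)c(Br)c1 | starting material
5 | 3,4,5-tris(benzyloxy)benzoyl chloride (tri-O-benzylgalloyl chloride) | O=C(Cl)c1cc(OCc2ccccc2)c(OCc2ccccc2)c(OCc2ccccc2)c1 | intermediate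
6 | 2,6-dibromo-4-formylphenyl 3,4,5-tris(benzyloxy)benzoate | O=Cc1cc(Br)c(OC(=O)c2cc(OCc3ccccc3)c(OCc3ccccc3)c(OCc3ccccc3)c2)c(Br)c1 | intermediate
7 | 3,5-dibromo-4-[3,4,5-tris(benzyloxy)benzoyloxy]benzoic acid | O=C(O)c1cc(Br)c(OC(=O)c2cc(OCc3ccccc3)c(OCc3ccccc3)c(OCc3ccccc3)c2)c(Br)c1 | intermediate
8 | 3,5-dibromo-4-[3,4,5-tris(benzyloxy)benzoyloxy]benzoyl chloride | O=C(Cl)c1cc(Br)c(OC(=O)c2cc(OCc3ccccc3)c(OCc3ccccc3)c(OCc3ccccc3)c2)c(Br)c1 | intermediate
9 | benzyl 3,5-dibromo-4-{3,5-dibromo-4-[3,4,5-tris(benzyloxy)benzoyloxy]benzoyl}oxybenzoate | O=C(OCc1ccccc1)c1cc(Br)c(OC(=O)c2cc(Br)c(OC(=O)c3cc(OCc4ccccc4)c(OCc4ccccc4)c(OCc4ccccc4)c3)c(Br)c2)c(Br)c1 | intermediate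
10 | bis(pinacolato)diboron | CC1(C)OB(OC1(C)C)B1OC(C)(C)C(C)(C)O1 | starting material
11 | benzyl 3,5-bis(4,4,5,5-tetramethyl-1,3,2-dioxaborolan-2-yl)-4-{3,5-bis(4,4,5,5-tetramethyl-1,3,2-dioxaborolan-2-yl)-4-[3,4,5-tris(benzyloxy)benzoyloxy]benzoyl}oxybenzoate | O=C(OCc1ccccc1)c1cc(B2OC(C)(C)C(C)(C)O2)c(OC(=O)c2cc(B3OC(C)(C)C(C)(C)O3)c(OC(=O)c3cc(OCc4ccccc4)c(OCc4ccccc4)c(OCc4ccccc4)c3)c(B3OC(C)(C)C(C)(C)O3)c2)c(B2OC(C)(C)C(C)(C)O2)c1 | intermediate
12 | benzyl 3,5-dihydroxy-4-{3,5-dihydroxy-4-[3,4,5-tris(benzyloxy)benzoyloxy]benzoyl}oxybenzoate | O=C(OCc1ccccc1)c1cc(O)c(OC(=O)c2cc(O)c(OC(=O)c3cc(OCc4ccccc4)c(OCc4ccccc4)c(OCc4ccccc4)c3)c(O)c2)c(O)c1 | intermediate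
13 | 3,5-dihydroxy-4-{3,5-dihydroxy-4-[(3,4,5-trihydroxybenzoyl)oxy]benzoyl}oxybenzoic acid | O=C(O)c1cc(O)c(OC(=O)c2cc(O)c(OC(=O)c3cc(O)c(O)c(O)c3)c(O)c2)c(O)c1 | target

Total step count: 6. Longest linear sequence: 5 (steps 2, 3, 4, 5 and 6, from 3 or 4).

Steps most likely to fail

Step 5. The fourfold exchange may stop short, with reductive loss of bromine at one or more positions, which would give deoxy analogues that are hard to remove. Pivalate or zerovalent palladium may also cut or shuffle the activated aryl esters during the borylation, and an acyl group may move to a neighbouring oxygen once the phenols appear. The fallback carries the flanking oxygens from the start as benzyl ethers and unveils all hydroxyls in a final hydrogenolysis; it sets out from acid chloride 5 (from 3 as in step 2) and returns to the route at target 13. Commercial 3,4,5-tris(benzyloxy)benzaldehyde would be debenzylated at the para oxygen only (MgBr2·OEt2, toluene/Et2O, reflux) to give 3,5-bis(benzyloxy)-4-hydroxybenzaldehyde F1. The ether cleaved is the one conjugated with the complexed aldehyde and crowded by two neighbours, the selectivity known from the conversion of 3,4,5-trimethoxybenzaldehyde into syringaldehyde. Acylation of F1 with 5 (Et3N, cat. DMAP, CH2Cl2) should give 2,6-bis(benzyloxy)-4-formylphenyl 3,4,5-tris(benzyloxy)benzoate F2, and Pinnick oxidation as in step 3 should give 3,5-bis(benzyloxy)-4-[3,4,5-tris(benzyloxy)benzoyloxy]benzoic acid F3. Its chloride, 3,5-bis(benzyloxy)-4-[3,4,5-tris(benzyloxy)benzoyloxy]benzoyl chloride F4 ((COCl)2, cat. DMF, used crude), would acylate a second portion of F1 to give 2,6-bis(benzyloxy)-4-formylphenyl 3,5-bis(benzyloxy)-4-[3,4,5-tris(benzyloxy)benzoyloxy]benzoate F5. A second Pinnick oxidation should give 3,5-bis(benzyloxy)-4-{3,5-bis(benzyloxy)-4-[3,4,5-tris(benzyloxy)benzoyloxy]benzoyl}oxybenzoic acid F6, whose seven benzyl ethers would be removed under the conditions of step 6 to give 13. Here too each ring has one free hydroxyl during assembly, so no para/meta choice arises.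

Step 6. A galloyl group may migrate from O4 to the neighbouring O3 once every phenol is free (para-to-meta isomerisation of the depside) during long contact with the catalyst support, or the hydrogenolysis may stall through poisoning by traces of bromide or boron. The fallback sets out from 12 and returns at 13 without a new compound: the four benzyl groups would be removed non-reductively with BCl3 and pentamethylbenzene as cation scavenger in CH2Cl2 at −78 °C, followed by a cold aqueous quench. The medium is strongly acidic and cold throughout, which should freeze acyl migration, and aryl esters are known to survive it.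

Step 3. The galloyl group may be lost by hydrolysis of the activated aryl ester in the aqueous medium, or a ring may be chlorinated by HOCl if trapping is slow. The fallback replaces the aldehyde oxidation by a protecting-group route; it sets out from 1 (and uses 5) and returns at 7. Acid 1 would be esterified with N,N-dimethylformamide di-tert-butyl acetal (toluene, 80 °C) to tert-butyl 3,5-dibromo-4-hydroxybenzoate F7. Acylation with 5 (Et3N, cat. DMAP, CH2Cl2) should give tert-butyl 3,5-dibromo-4-[3,4,5-tris(benzyloxy)benzoyloxy]benzoate F8, and TFA/CH2Cl2 at rt would cleave the tert-butyl ester under anhydrous acid to give 7.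

Further compounds
F1 | step 5 | 3,5-bis(benzyloxy)-4-hydroxybenzaldehyde | O=Cc1cc(OCc2ccccc2)c(O)c(OCc2ccccc2)c1
F2 | step 5 | 2,6-bis(benzyloxy)-4-formylphenyl 3,4,5-tris(benzyloxy)benzoate | O=Cc1cc(OCc2ccccc2)c(OC(=O)c2cc(OCc3ccccc3)c(OCc3ccccc3)c(OCc3ccccc3)c2)c(OCc2ccccc2)c1
F3 | step 5 | 3,5-bis(benzyloxy)-4-[3,4,5-tris(benzyloxy)benzoyloxy]benzoic acid | O=C(O)c1cc(OCc2ccccc2)c(OC(=O)c2cc(OCc3ccccc3)c(OCc3ccccc3)c(OCc3ccccc3)c2)c(OCc2ccccc2)c1
F4 | step 5 | 3,5-bis(benzyloxy)-4-[3,4,5-tris(benzyloxy)benzoyloxy]benzoyl chloride | O=C(Cl)c1cc(OCc2ccccc2)c(OC(=O)c2cc(OCc3ccccc3)c(OCc3ccccc3)c(OCc3ccccc3)c2)c(OCc2ccccc2)c1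
F5 | step 5 | 2,6-bis(benzyloxy)-4-formylphenyl 3,5-bis(benzyloxy)-4-[3,4,5-tris(benzyloxy)benzoyloxy]benzoate | O=Cc1cc(OCc2ccccc2)c(OC(=O)c2cc(OCc3ccccc3)c(OC(=O)c3cc(OCc4ccccc4)c(OCc4ccccc4)c(OCc4ccccc4)c3)c(OCc3ccccc3)c2)c(OCc2ccccc2)c1
F6 | step 5 | 3,5-bis(benzyloxy)-4-{3,5-bis(benzyloxy)-4-[3,4,5-tris(benzyloxy)benzoyloxy]benzoyl}oxybenzoic acid | O=C(O)c1cc(OCc2ccccc2)c(OC(=O)c2cc(OCc3ccccc3)c(OC(=O)c3cc(OCc4ccccc4)c(OCc4ccccc4)c(OCc4ccccc4)c3)c(OCc3ccccc3)c2)c(OCc2ccccc2)c1
F0 | step 6 | none | none
F7 | step 3 | tert-butyl 3,5-dibromo-4-hydroxybenzoate | CC(C)(C)OC(=O)c1cc(Br)c(O)c(Br)c1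
F8 | step 3 | tert-butyl 3,5-dibromo-4-[3,4,5-tris(benzyloxy)benzoyloxy]benzoate | CC(C)(C)OC(=O)c1cc(Br)c(OC(=O)c2cc(OCc3ccccc3)c(OCc3ccccc3)c(OCc3ccccc3)c2)c(Br)c1
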